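**Strategy.** Ring A is disconnected by removing C3. The C2 ketone and the C19 carboxyl carbon on C4 stand in a 1,4 (dissonant) relationship that no aldol or Claisen closure of ring A provides, whereas one-carbon enlargement of a five-membered β-keto ester does. The key step is a radical ring expansion in which the bromomethyl carbon on C4 becomes C3, forming C2–C3 and breaking C2–C4, so that ring A appears on an intact trans C5/C10 fusion. The precursor is a trans-hydrindanone (C10–C1–C2(=O)–C4–C5) made by Dieckmann closure, carrying CO2tBu and CH2Br on C4; ring B already bears the C8 methylene and a pivaloyloxyethyl chain on C9.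

Key step: step 12

Remark: labdane numbering is used throughout (α = face of H-5, β = face of the C10 methyl); C8 passes through the ring expansion as the exocyclic methylene and O12 as a pivalate, both spectators there, so that C2 is the only carbonyl to mask afterwards; the C4 configuration of 18–21 has no consequence.

## Route

Step 1
Reactants: 1 tert-butyl 4-oxobutanoate; 2 but-3-en-2-one
Product: 3 tert-butyl (S)-3-formyl-6-oxoheptanoate
Conditions: (S)-α,α-diphenylprolinol methyl ether (5 mol%), ethyl 3,4-dihydroxybenzoate (20 mol%), neat, 4 °C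
Reagents that add atoms: none
Why: Enamine-catalysed Michael addition of the aldehyde to the enone, in which the (S)-configured catalyst shields one face of the (E)-enamine so that C5 should form with the (S) configuration.

Step 2
Reactants: 3 tert-butyl (S)-3-formyl-6-oxoheptanoate
Product: 5 tert-butyl (S)-2-(4-oxocyclohex-2-en-1-yl)acetate, via aldol adduct 4 (not isolated)
Conditions: LiOH·H2O (0.3 equiv), i-PrOH, 25 °C
Reagents that add atoms: none
Why: Intramolecular aldol condensation of the 1,5-keto aldehyde closes ring B as the conjugated enone under hydroxide catalysis mild enough that the enolisable C5 centre should not racemise before ring closure.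

Step 3
Reactants: 5 tert-butyl (S)-2-(4-oxocyclohex-2-en-1-yl)acetate
Product: 6 tert-butyl 2-[(1S,2S)-2-methyl-4-(trimethylsilyloxy)cyclohex-3-en-1-yl]acetate
Conditions: MeMgBr (1.5 equiv), CuBr·SMe2 (5 mol%), Me3SiCl (2 equiv), THF, −78 °C; then NEt3
Reagents that add atoms: methylmagnesium bromide C[Mg]Br; chlorotrimethylsilane C[Si](C)(C)Cl
Why: Copper-catalysed conjugate addition of the Grignard reagent, accelerated by the silyl chloride, brings in the C20 methyl anti to the C5 side chain and traps the enolate as its silyl enol ether, the new C10 centre being erased again in step 4.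

Step 4
Reactants: 6 tert-butyl 2-[(1S,2S)-2-methyl-4-(trimethylsilyloxy)cyclohex-3-en-1-yl]acetate
Product: 7 tert-butyl (S)-2-(2-methyl-4-oxocyclohex-2-en-1-yl)acetate
Conditions: Pd(OAc)2 (10 mol%), O2 (1 atm), DMSO, 40 °C
Reagents that add atoms: none
Why: Saegusa–Ito oxidation, in which the palladium enolate formed from the silyl enol ether undergoes β-hydride elimination towards C10 and so returns the enone with the methyl group now on C10.

Step 5
Reactants: 7 tert-butyl (S)-2-(2-methyl-4-oxocyclohex-2-en-1-yl)acetate; 8 tert-butyl[(1-methoxyethenyl)oxy]dimethylsilane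
Product: 9 tert-butyl 2-[4-(tert-butyldimethylsilyloxy)-2-(2-methoxy-2-oxoethyl)-2-methylcyclohex-3-en-1-yl]acetate (5α-H 10β-CH3)
Conditions: Tf2NH (1 mol%), CH2Cl2, −78 °C; then NEt3
Reagents that add atoms: none
Why: Mukaiyama–Michael addition with silyl transfer (silyl triflimide formed from the acid catalyst), in which the ketene acetal should attack C10 anti to the C5 side chain, held pseudoaxial by allylic strain with the C10 methyl, so that the quaternary centre forms with C1 trans to C4 and the enol ether stays fixed between C8 and C9.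

Step 6
Reactants: 9 tert-butyl 2-[4-(tert-butyldimethylsilyloxy)-2-(2-methoxy-2-oxoethyl)-2-methylcyclohex-3-en-1-yl]acetate (5α-H 10β-CH3); 10 allyl methyl carbonate
Product: 12 tert-butyl 2-[2-(2-methoxy-2-oxoethyl)-2-methyl-4-oxo-3-(prop-2-en-1-yl)cyclohexyl]acetate (5α-H 9α-H 10β-CH3), via 9-epimer 11 (not isolated)
Conditions: Pd2(dba)3 (2.5 mol%; dba = dibenzylideneacetone), Ph2PCH2CH2PPh2 (6 mol%), Bu4N[Ph3SiF2] (20 mol%), THF, 25 → 40 °C; then NaOMe (0.2 equiv), MeOH, 25 °C
Reagents that add atoms: none
Why: Tsuji allylation of the silyl enol ether, in which methoxide released from the carbonate unmasks the enolate only between C8 and C9 for capture by the π-allylpalladium complex at C9, and the methoxide equilibration should then favour the equatorial allyl group (9α-H), the minor epimer being resubmitted.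

Step 7
Reactants: 12 tert-butyl 2-[2-(2-methoxy-2-oxoethyl)-2-methyl-4-oxo-3-(prop-2-en-1-yl)cyclohexyl]acetate (5α-H 9α-H 10β-CH3)
Product: 15 tert-butyl 2-[3-(2-hydroxyethyl)-2-(2-methoxy-2-oxoethyl)-2-methyl-4-oxocyclohexyl]acetate (5α-H 9α-H 10β-CH3), via ozonide 13 (not isolated), via aldehyde 14 (not isolated)
Conditions: O3, CH2Cl2, −78 °C; Me2S, −78 → 0 °C; then NaBH4, EtOH, −78 °C
Reagents that add atoms: ozone [O-][O+]=O
Why: Ozonolysis of the only alkene with reductive work-up, then aldehyde-selective borohydride reduction at low temperature, where the hindered C8 ketone next to C9 and C10 should stay untouched.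

Step 8
Reactants: 15 tert-butyl 2-[3-(2-hydroxyethyl)-2-(2-methoxy-2-oxoethyl)-2-methyl-4-oxocyclohexyl]acetate (5α-H 9α-H 10β-CH3)
Product: 16 tert-butyl 2-[2-(2-methoxy-2-oxoethyl)-2-methyl-4-oxo-3-(2-pivaloyloxyethyl)cyclohexyl]acetate (5α-H 9α-H 10β-CH3)
Conditions: t-BuCOCl, pyridine, DMAP (5 mol%), CH2Cl2, 0 → 25 °C
Reagents that add atoms: pivaloyl chloride CC(C)(C)C(=O)Cl
Why: Acylation of the primary alcohol gives a hindered ester that has no α-hydrogen, resists the bases of steps 9–14 and is removed by the hydride reduction of step 15.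

Step 9
Reactants: 16 tert-butyl 2-[2-(2-methoxy-2-oxoethyl)-2-methyl-4-oxo-3-(2-pivaloyloxyethyl)cyclohexyl]acetate (5α-H 9α-H 10β-CH3)
Product: 17 tert-butyl 2-[2-(2-methoxy-2-oxoethyl)-2-methyl-4-methylidene-3-(2-pivaloyloxyethyl)cyclohexyl]acetate (5α-H 9α-H 10β-CH3)
Conditions: Ph3PCH3Br (3 equiv), KOtBu (2.8 equiv), toluene, 25 → 80 °C
Reagents that add atoms: methyltriphenylphosphonium bromide C[P+](c1ccccc1)(c1ccccc1)c1ccccc1.[Br-]
Why: Wittig methylenation of the hindered C8 ketone with excess ylide, to which the three esters are inert, installs C17 and at the same time fixes the C9 configuration by removing the adjacent carbonyl.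

Step 10
Reactants: 17 tert-butyl 2-[2-(2-methoxy-2-oxoethyl)-2-methyl-4-methylidene-3-(2-pivaloyloxyethyl)cyclohexyl]acetate (5α-H 9α-H 10β-CH3)
Product: 18 tert-butyl 3a-methyl-5-methylidene-2-oxo-4-(2-pivaloyloxyethyl)octahydro-1H-indene-1-carboxylate (trans-fused)
Conditions: KOtBu (2.2 equiv), THF, 0 → 25 °C; then AcOH
Reagents that add atoms: none
Why: Dieckmann condensation in which only the C4 enolate finds an electrophilic partner, the methyl ester at C2, because the tert-butyl ester is no acceptor, so the trans-fused cyclopentanone with the ketone at C2 and the carboxylate on C4 should form as its stabilised enolate.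

Step 11
Reactants: 18 tert-butyl 3a-methyl-5-methylidene-2-oxo-4-(2-pivaloyloxyethyl)octahydro-1H-indene-1-carboxylate (trans-fused)
Product: 19 tert-butyl 1-(bromomethyl)-3a-methyl-5-methylidene-2-oxo-4-(2-pivaloyloxyethyl)octahydro-1H-indene-1-carboxylate (trans-fused)
Conditions: NaH (1.1 equiv), THF–DMPU (4:1), 0 °C; CH2Br2 (8 equiv), 50 °C
Reagents that add atoms: dibromomethane BrCBr
Why: C-alkylation of the sodium enolate of the β-keto ester with excess dibromomethane makes C4 quaternary, the electrophile being expected anti to the C10 methyl although this configuration is lost in step 12.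

Step 12
Reactants: 19 tert-butyl 1-(bromomethyl)-3a-methyl-5-methylidene-2-oxo-4-(2-pivaloyloxyethyl)octahydro-1H-indene-1-carboxylate (trans-fused)
Product: 20 tert-butyl 2-oxo-12-pivaloyloxy-13,14,15,16,18-pentanorlabd-8(17)-en-19-oate
Conditions: Bu3SnH (1.3 equiv) and AIBN (0.1 equiv) added over 6 h, benzene (0.01 M), 80 °C
Reagents that add atoms: none
Why: Dowd–Beckwith ring expansion, in which the stannyl radical abstracts bromine, the primary radical adds 3-exo-trig to the adjacent C2 carbonyl, and the cyclopropyloxy radical undergoes β-scission of the C2–C4 bond to the ester-stabilised tertiary C4 radical, which takes hydrogen from the tin hydride. The closest known reaction type is the tin hydride ring expansion of 2-(bromomethyl)-2-alkoxycarbonylcyclopentanones to 3-oxocyclohexanecarboxylates. Ring A is not closed by a new ring-forming bond but arises by one-carbon enlargement of the five-membered ring (3-exo closure, then ring opening), so the trans C5/C10 fusion is carried over unchanged. The only new stereocentre, C4–H, is set by hydrogen transfer to the face away from the C10 methyl and is planarised again in step 14. The step needs β-scission towards C4 and not back to the primary radical, which the ester stabilisation secures, and rearrangement faster than direct reduction, which slow hydride addition at high dilution secures. The quaternary β-keto ester cannot enolise, and the C8 methylene, too remote and hindered to trap either radical, is a spectator like the pivalate.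

Step 13
Reactants: 20 tert-butyl 2-oxo-12-pivaloyloxy-13,14,15,16,18-pentanorlabd-8(17)-en-19-oate
Product: 21 tert-butyl 2,2-ethylenedioxy-12-pivaloyloxy-13,14,15,16,18-pentanorlabd-8(17)-en-19-oate
Conditions: HOCH2CH2OH (5 equiv), pyridinium p-toluenesulfonate (10 mol%), benzene, reflux (Dean–Stark)
Reagents that add atoms: ethylene glycol OCCO
Why: Acid-catalysed ketalisation of the unhindered C2 ketone with a buffered acid that should neither isomerise the exocyclic alkene nor cleave the tert-butyl ester.

Step 14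
Reactants: 21 tert-butyl 2,2-ethylenedioxy-12-pivaloyloxy-13,14,15,16,18-pentanorlabd-8(17)-en-19-oate
Product: 22 tert-butyl 2,2-ethylenedioxy-12-pivaloyloxy-13,14,15,16-tetranorlabd-8(17)-en-19-oate
Conditions: LiN(i-Pr)2 (1.5 equiv), THF, −78 → −30 °C; MeI (5 equiv), DMPU, −78 → 0 °C
Reagents that add atoms: iodomethane CI
Why: Ester enolate alkylation in which iodomethane should approach C4 from the α-face (equatorial), the β-face being blocked by the axial C10 methyl and the axial ketal oxygen on C2, giving the 4α-methyl (C18) and the axial 4β-carboxylate (C19).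

Step 15
Reactants: 22 tert-butyl 2,2-ethylenedioxy-12-pivaloyloxy-13,14,15,16-tetranorlabd-8(17)-en-19-oate
Product: 23 2,2-ethylenedioxy-13,14,15,16-tetranorlabd-8(17)-ene-12,19-diol
Conditions: LiAlH4 (4 equiv), THF, 0 → 65 °C
Reagents that add atoms: none
Why: Hydride reduction converts the hindered tert-butyl ester into the C19 carbinol and cleaves the pivalate in the same operation, the ketal and the alkene being inert.

Step 16
Reactants: 23 2,2-ethylenedioxy-13,14,15,16-tetranorlabd-8(17)-ene-12,19-diol
Product: 24 12-bromo-2,2-ethylenedioxy-13,14,15,16-tetranorlabd-8(17)-en-19-ol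
Conditions: CBr4 (1.2 equiv), PPh3 (1.3 equiv), CH2Cl2, 0 °C
Reagents that add atoms: tetrabromomethane BrC(Br)(Br)Br
Why: The Appel reaction ends in an SN2 displacement and should therefore convert only the unhindered C12 carbinol, the axial neopentyl C19 carbinol being unable to undergo backside attack.

Step 17
Reactants: 24 12-bromo-2,2-ethylenedioxy-13,14,15,16-tetranorlabd-8(17)-en-19-ol
Product: 25 12-bromo-2,2-ethylenedioxy-13,14,15,16-tetranorlabd-8(17)-en-19-yl acetate
Conditions: Ac2O, pyridine, DMAP (10 mol%), 25 °C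
Reagents that add atoms: acetic anhydride CC(=O)OC(C)=O
Why: DMAP-catalysed acetylation of the remaining neopentyl primary alcohol installs the C19 acetate of the target.

Step 18
Reactants: 25 12-bromo-2,2-ethylenedioxy-13,14,15,16-tetranorlabd-8(17)-en-19-yl acetate
Product: 26 12-bromo-2,2-ethylenedioxy-7α-hydroxy-13,14,15,16-tetranorlabd-8(17)-en-19-yl acetate
Conditions: SeO2 (0.5 equiv), t-BuOOH (3 equiv), CH2Cl2, 0 → 25 °C
Reagents that add atoms: selenium dioxide O=[Se]=O; tert-butyl hydroperoxide CC(C)(C)OO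
Why: Selenium dioxide allylic oxidation (ene reaction at C17 with loss of the axial C7 hydrogen, then [2,3]-sigmatropic shift) should attack the ring methylene C7 in preference to the methine C9 and deliver oxygen axially, giving the 7α-alcohol with the 8(17)-alkene restored.

Step 19
Reactants: 26 12-bromo-2,2-ethylenedioxy-7α-hydroxy-13,14,15,16-tetranorlabd-8(17)-en-19-yl acetate
Product: 27 12-bromo-2,2-ethylenedioxy-7α-triethylsilyloxy-13,14,15,16-tetranorlabd-8(17)-en-19-yl acetate
Conditions: Et3SiCl, imidazole, DMF, 0 → 25 °C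
Reagents that add atoms: chlorotriethylsilane CC[Si](Cl)(CC)CC
Why: Silylation of the secondary allylic alcohol prevents protonation of the organozinc reagent in step 22, and the group falls off in the final acidic step.

Step 20
Reactants: 28 but-2-yn-1-ol
Product: 30 (Z)-3-iodobut-2-en-1-ol, via alkenylaluminate 29 (not isolated)
Conditions: NaAlH2(OCH2CH2OMe)2 (1.5 equiv), THF, 0 → 25 °C; then I2 (2 equiv), −78 → 0 °C
Reagents that add atoms: iodine II
Why: Hydroxyl-directed trans-hydroalumination of the propargylic alcohol places aluminium on C3 cis to the carbinol carbon in a five-membered aluminate, and iodinolysis with retention gives the (Z)-vinyl iodide.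

Step 21
Reactants: 30 (Z)-3-iodobut-2-en-1-ol
Product: 31 tert-butyl{[(Z)-3-iodobut-2-en-1-yl]oxy}dimethylsilane
Conditions: t-BuMe2SiCl, imidazole, CH2Cl2, 25 °C
Reagents that add atoms: tert-butylchlorodimethylsilane CC(C)(C)[Si](C)(C)Cl
Why: Silylation of the primary allylic alcohol removes the acidic proton before the organozinc coupling.

Step 22
Reactants: 27 12-bromo-2,2-ethylenedioxy-7α-triethylsilyloxy-13,14,15,16-tetranorlabd-8(17)-en-19-yl acetate; 31 tert-butyl{[(Z)-3-iodobut-2-en-1-yl]oxy}dimethylsilane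
Product: 33 15-(tert-butyldimethylsilyloxy)-2,2-ethylenedioxy-7α-triethylsilyloxylabda-8(17),13Z-dien-19-yl acetate, via alkylzinc bromide 32 (not isolated)
Conditions: Zn dust (3 equiv), LiCl (1.5 equiv), THF, 50 °C; then 31 (1.3 equiv), PdCl2(dppf) (5 mol%; dppf = 1,1′-bis(diphenylphosphino)ferrocene), 25 → 50 °C
Reagents that add atoms: none
Why: Negishi coupling, in which zinc inserts into the primary C12–Br bond and the alkylzinc bromide couples with the vinyl iodide under palladium catalysis with retention of the (Z) geometry, the bidentate ligand suppressing β-hydride elimination and the acetate and ketal tolerating the organozinc.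

Step 23
Reactants: 33 15-(tert-butyldimethylsilyloxy)-2,2-ethylenedioxy-7α-triethylsilyloxylabda-8(17),13Z-dien-19-yl acetate
Product: 34 7α,15-dihydroxy-2-oxolabda-8(17),13Z-dien-19-yl acetate (CNP0277693.2)
Conditions: AcOH–THF–H2O (3:1:1), 45 °C
Reagents that add atoms: water O
Why: Aqueous acetic acid should hydrolyse both silyl ethers and the strained C2 dioxolane (relief of the 1,3-diaxial contacts with C19 and C20) without ionising the allylic alcohols, isomerising the alkenes or cleaving the acetate.

## Compound list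

1 | tert-butyl 4-oxobutanoate | O=CCCC(=O)OC(C)(C)C | starting material
2 | but-3-en-2-one | CC(=O)C=C | starting material
3 | tert-butyl (S)-3-formyl-6-oxoheptanoate | O=C[C@H](CC(=O)OC(C)(C)C)CCC(C)=O | intermediate
4 | tert-butyl 2-[(1S)-2-hydroxy-4-oxocyclohexyl]acetate (aldol adduct; carbinol configuration open) | O=C1CC(O)[C@H](CC(=O)OC(C)(C)C)CC1 | intermediate
5 | tert-butyl (S)-2-(4-oxocyclohex-2-en-1-yl)acetate | O=C1C=C[C@H](CC(=O)OC(C)(C)C)CC1 | intermediate
6 | tert-butyl 2-[(1S,2S)-2-methyl-4-(trimethylsilyloxy)cyclohex-3-en-1-yl]acetate (methyl trans to the side chain) | C[Si](C)(C)OC1=C[C@@H](C)[C@H](CC(=O)OC(C)(C)C)CC1 | intermediate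
7 | tert-butyl (S)-2-(2-methyl-4-oxocyclohex-2-en-1-yl)acetate | O=C1C=C(C)[C@H](CC(=O)OC(C)(C)C)CC1 | intermediate
8 | tert-butyl[(1-methoxyethenyl)oxy]dimethylsilane | C=C(OC)O[Si](C)(C)C(C)(C)C | starting material
9 | tert-butyl 2-[4-(tert-butyldimethylsilyloxy)-2-(2-methoxy-2-oxoethyl)-2-methylcyclohex-3-en-1-yl]acetate (5α-H 10β-CH3; the two acetate arms trans) | COC(=O)C[C@]1(C)C=C(O[Si](C)(C)C(C)(C)C)CC[C@H]1CC(=O)OC(C)(C)C | intermediate
10 | allyl methyl carbonate | C=CCOC(=O)OC | starting material
11 | 9β-H epimer of ketone 12 (allyl axial) | C=CC[C@@H]1C(=O)CC[C@@H](CC(=O)OC(C)(C)C)[C@]1(C)CC(=O)OC | intermediate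
12 | tert-butyl 2-[2-(2-methoxy-2-oxoethyl)-2-methyl-4-oxo-3-(prop-2-en-1-yl)cyclohexyl]acetate (5α-H 9α-H 10β-CH3) | C=CC[C@H]1C(=O)CC[C@@H](CC(=O)OC(C)(C)C)[C@]1(C)CC(=O)OC | intermediate
13 | ozonide of 12 (3-substituted 1,2,4-trioxolane; acetal carbon configuration open) | C1(OCOO1)C[C@H]2C(=O)CC[C@@H](CC(=O)OC(C)(C)C)[C@]2(C)CC(=O)OC | intermediate
14 | tert-butyl 2-[2-(2-methoxy-2-oxoethyl)-2-methyl-4-oxo-3-(2-oxoethyl)cyclohexyl]acetate (5α-H 9α-H 10β-CH3) | O=CC[C@H]1C(=O)CC[C@@H](CC(=O)OC(C)(C)C)[C@]1(C)CC(=O)OC | intermediate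
15 | tert-butyl 2-[3-(2-hydroxyethyl)-2-(2-methoxy-2-oxoethyl)-2-methyl-4-oxocyclohexyl]acetate (5α-H 9α-H 10β-CH3) | OCC[C@H]1C(=O)CC[C@@H](CC(=O)OC(C)(C)C)[C@]1(C)CC(=O)OC | intermediate
16 | tert-butyl 2-[2-(2-methoxy-2-oxoethyl)-2-methyl-4-oxo-3-(2-pivaloyloxyethyl)cyclohexyl]acetate (5α-H 9α-H 10β-CH3) | CC(C)(C)C(=O)OCC[C@H]1C(=O)CC[C@@H](CC(=O)OC(C)(C)C)[C@]1(C)CC(=O)OC | intermediate
17 | tert-butyl 2-[2-(2-methoxy-2-oxoethyl)-2-methyl-4-methylidene-3-(2-pivaloyloxyethyl)cyclohexyl]acetate (5α-H 9α-H 10β-CH3) | CC(C)(C)C(=O)OCC[C@H]1C(=C)CC[C@@H](CC(=O)OC(C)(C)C)[C@]1(C)CC(=O)OC | intermediate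
18 | tert-butyl 3a-methyl-5-methylidene-2-oxo-4-(2-pivaloyloxyethyl)octahydro-1H-indene-1-carboxylate (trans-fused; 5α-H 9α-H 10β-CH3; C4 enolisable and left open) | CC(C)(C)OC(=O)C1C(=O)C[C@@]2(C)[C@H]1CCC(=C)[C@@H]2CCOC(=O)C(C)(C)C | intermediate
19 | tert-butyl 1-(bromomethyl)-3a-methyl-5-methylidene-2-oxo-4-(2-pivaloyloxyethyl)octahydro-1H-indene-1-carboxylate (trans-fused; CH2Br α and CO2tBu β on C4) | BrC[C@]1(C(=O)OC(C)(C)C)C(=O)C[C@@]2(C)[C@H]1CCC(=C)[C@@H]2CCOC(=O)C(C)(C)C | intermediate
20 | tert-butyl 2-oxo-12-pivaloyloxy-13,14,15,16,18-pentanorlabd-8(17)-en-19-oate (4α-H drawn; either C4 epimer serves) | CC(C)(C)OC(=O)[C@H]1CC(=O)C[C@@]2(C)[C@H]1CCC(=C)[C@@H]2CCOC(=O)C(C)(C)C | intermediate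
21 | tert-butyl 2,2-ethylenedioxy-12-pivaloyloxy-13,14,15,16,18-pentanorlabd-8(17)-en-19-oate | CC(C)(C)OC(=O)[C@H]1CC2(OCCO2)C[C@@]3(C)[C@H]1CCC(=C)[C@@H]3CCOC(=O)C(C)(C)C | intermediate
22 | tert-butyl 2,2-ethylenedioxy-12-pivaloyloxy-13,14,15,16-tetranorlabd-8(17)-en-19-oate | CC(C)(C)OC(=O)[C@@]1(C)CC2(OCCO2)C[C@@]3(C)[C@H]1CCC(=C)[C@@H]3CCOC(=O)C(C)(C)C | intermediate
23 | 2,2-ethylenedioxy-13,14,15,16-tetranorlabd-8(17)-ene-12,19-diol | OC[C@@]1(C)CC2(OCCO2)C[C@@]3(C)[C@H]1CCC(=C)[C@@H]3CCO | intermediate
24 | 12-bromo-2,2-ethylenedioxy-13,14,15,16-tetranorlabd-8(17)-en-19-ol | OC[C@@]1(C)CC2(OCCO2)C[C@@]3(C)[C@H]1CCC(=C)[C@@H]3CCBr | intermediate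
25 | 12-bromo-2,2-ethylenedioxy-13,14,15,16-tetranorlabd-8(17)-en-19-yl acetate | CC(=O)OC[C@@]1(C)CC2(OCCO2)C[C@@]3(C)[C@H]1CCC(=C)[C@@H]3CCBr | intermediate
26 | 12-bromo-2,2-ethylenedioxy-7α-hydroxy-13,14,15,16-tetranorlabd-8(17)-en-19-yl acetate | CC(=O)OC[C@@]1(C)CC2(OCCO2)C[C@@]3(C)[C@H]1C[C@@H](O)C(=C)[C@@H]3CCBr | intermediate
27 | 12-bromo-2,2-ethylenedioxy-7α-triethylsilyloxy-13,14,15,16-tetranorlabd-8(17)-en-19-yl acetate | CC(=O)OC[C@@]1(C)CC2(OCCO2)C[C@@]3(C)[C@H]1C[C@@H](O[Si](CC)(CC)CC)C(=C)[C@@H]3CCBr | intermediate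
28 | but-2-yn-1-ol | CC#CCO | starting material
29 | sodium 2,2-bis(2-methoxyethoxy)-3-methyl-2,5-dihydro-1,2-oxaaluminol-2-uide (cyclic alkenylaluminate) | CC1=CCO[Al-]1(OCCOC)OCCOC.[Na+] | intermediate
30 | (Z)-3-iodobut-2-en-1-ol | C/C(I)=C/CO | intermediate
31 | tert-butyl{[(Z)-3-iodobut-2-en-1-yl]oxy}dimethylsilane | C/C(I)=C/CO[Si](C)(C)C(C)(C)C | intermediate
32 | (19-acetoxy-2,2-ethylenedioxy-7α-triethylsilyloxy-13,14,15,16-tetranorlabd-8(17)-en-12-yl)zinc bromide | CC(=O)OC[C@@]1(C)CC2(OCCO2)C[C@@]3(C)[C@H]1C[C@@H](O[Si](CC)(CC)CC)C(=C)[C@@H]3CC[Zn]Br | intermediate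
33 | 15-(tert-butyldimethylsilyloxy)-2,2-ethylenedioxy-7α-triethylsilyloxylabda-8(17),13Z-dien-19-yl acetate | CC(=O)OC[C@@]1(C)CC2(OCCO2)C[C@@]3(C)[C@H]1C[C@@H](O[Si](CC)(CC)CC)C(=C)[C@@H]3CC/C(C)=C\CO[Si](C)(C)C(C)(C)C | intermediate
34 | 7α,15-dihydroxy-2-oxolabda-8(17),13Z-dien-19-yl acetate (CNP0277693.2) | C=C1[C@H](O)C[C@H]2[C@@](C)(COC(C)=O)CC(=O)C[C@]2(C)[C@H]1CC/C(C)=C\CO | target

## Step count and risk

Total: 23 steps (21 in the main line, 2 for vinyl iodide 31). Longest linear sequence: 21 steps (steps 1–19, 22 and 23).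

The three steps most likely to fail:

1. **Step 12 (key step).** The primary radical may be reduced by the tin hydride before it adds to the C2 carbonyl, which would leave a 4-methyl β-keto ester. The bromomethylation that feeds it (step 11) may also suffer from O-alkylation at the hindered C4. The fallback sets out from 18 and comes back at 20. It replaces the radical route by the polar zinc-carbenoid homologation of the β-keto ester (Et2Zn and CH2I2, CH2Cl2, 0 °C). The zinc enolate is cyclopropanated, and the donor–acceptor cyclopropanolate opens between C2 and C4 to give the γ-keto ester on protonation (no new compound, F0). The carbenoid is kept to about three equivalents at 0 °C, because the hindered C8 methylene should be cyclopropanated much more slowly than the enolate reacts.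

2. **Step 6.** Desilylation of the hindered enol ether may be slow. Proton transfer within the liberated enolate may erode the regiocontrol or lead to double allylation, and the equilibration at C9 may stop at an unfavourable epimer ratio. The fallback sets out from 9 and comes back at 12, and it makes the C9–C11 bond by a radical instead of an enolate. N-Bromosuccinimide (THF, −78 °C) converts 9 into the C9 α-bromo ketone tert-butyl 2-[3-bromo-2-(2-methoxy-2-oxoethyl)-2-methyl-4-oxocyclohexyl]acetate F1. Keck radical allylation (allyltributylstannane, AIBN, benzene, 80 °C) then installs the allyl group at the same carbon, and the methoxide equilibration of step 6 gives 12.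

3. **Step 18.** Oxygen may be delivered with poor facial selectivity in the sigmatropic shift, giving the equatorial alcohol, or the product may be over-oxidised to the enone. The fallback sets out from 25 and comes back at 26. The crude mixture containing the 7β-alcohol 12-bromo-2,2-ethylenedioxy-7β-hydroxy-13,14,15,16-tetranorlabd-8(17)-en-19-yl acetate F2 is oxidised with Dess–Martin periodinane to the enone 12-bromo-2,2-ethylenedioxy-7-oxo-13,14,15,16-tetranorlabd-8(17)-en-19-yl acetate F3. Corey–Bakshi–Shibata reduction of F3 with (S)-2-methyl-CBS-oxazaborolidine and catecholborane (−78 °C) is a reagent-controlled 1,2-reduction in which the alkenyl carbon C8 acts as the large group, and it should give the 7α-alcohol.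

Further compounds
F0 | step 12 | none | none
F1 | step 6 | tert-butyl 2-[3-bromo-2-(2-methoxy-2-oxoethyl)-2-methyl-4-oxocyclohexyl]acetate (5α-H 10β-CH3; C9 open) | BrC1C(=O)CC[C@@H](CC(=O)OC(C)(C)C)[C@]1(C)CC(=O)OC
F2 | step 18 | 12-bromo-2,2-ethylenedioxy-7β-hydroxy-13,14,15,16-tetranorlabd-8(17)-en-19-yl acetate | CC(=O)OC[C@@]1(C)CC2(OCCO2)C[C@@]3(C)[C@H]1C[C@H](O)C(=C)[C@@H]3CCBr
F3 | step 18 | 12-bromo-2,2-ethylenedioxy-7-oxo-13,14,15,16-tetranorlabd-8(17)-en-19-yl acetate | CC(=O)OC[C@@]1(C)CC2(OCCO2)C[C@@]3(C)[C@H]1CC(=O)C(=C)[C@@H]3CCBr
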